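**Numbering used throughout:** ring B is O1, C2, C3, C3a, C7a; ring A is C3a, C4, C5, C6, C7, C7a; C9 is the hydroxymethyl carbon on C3; ring C is C1'–C6' (C1' carbinol, C3' hydroxyl, C4' methoxyl).

## The problem

The target (35) is a trans-2,3-disubstituted 2,3-dihydrobenzofuran. C2 is bonded to the fully substituted carbinol carbon C1' of a cyclohexane (ring C) that also carries 3'-OH and 4'-OMe; C3 carries the hydroxymethyl carbon C9; ring A carries OMe on C7 and a 3-hydroxypropyl chain on C5.

There are five stereocentres (2S, 3R, 1'S, 3'S, 4'S). C2 and C3 can be set together as a trans pair. C1' can direct C3' and C4', because its hydroxyl lies cis to the 3'-OH and can steer an epoxidation that is then opened trans-diaxially.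

C1' and C2 cannot control each other. C1' is stereogenic only because one ring branch holds the remote C3'–C4' functionality, and its two ring methylene neighbours are sterically alike. Two independent sources of absolute configuration are therefore needed.

C2 is a neopentyl-type secondary carbon, so O1–C2 is best not made by substitution; the oxygen should arrive on C2 as a carbonyl oxygen. The tertiary carbinol, the cyclic enol ethers that appear on the way and the electron-rich ring A will not tolerate strong acid or oxidants, and the tertiary hydroxyl must be told apart from two primary ones.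

The feature that opens the key step is the pattern of ring A: O-bearing C7a next to methoxylated C7, the chain on C5, hydrogen on C4 and C6. This maps onto the enol ether C7a=C3a of a dihydrofuran, a methoxycarbene carbon (C7), a terminal alkyne (C6–H and C5–chain) and one carbonyl ligand (C4). The oxygen that the carbonyl ligand leaves on C4 then has to be removed.

## Retrosynthesis

**C4'–OMe and the epoxide C–O bonds (35 ⇐ 34 ⇐ 33).** Cutting the C4'–OMe bond of 35 gives the cis-epoxy alcohol 34 and methanol; cutting the epoxide gives cyclohexenol 33. The cis-1,3 diol with a trans methoxyl is what a hydroxyl-directed epoxidation followed by diaxial opening delivers. Carrying an oxygenated ring C through the whole route would add two protected oxygens to the aldol, lithiation and benzannulation steps, and would give up the conformational anchor that the large C2 substituent provides late on. The precursor 33 has two fewer stereocentres. The forward steps must epoxidise cis to the C1' hydroxyl and open at C4', not C3'.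

**Silyl ethers and the C4–H bond (33 ⇐ 32 ⇐ 31 ⇐ 30).** The benzannulation leaves a hydroxyl on C4, so 32 is traced to triflate 31 and phenol 30. Triethylsilyl on the tertiary oxygen and tert-butyldimethylsilyl on the two primary ones are all removed by fluoride in one step, so no selective deprotection is asked for. The forward steps must triflate a flanked phenol and reduce the triflate without touching the ring C alkene.

**C6–C7, C4–C5 and C3a–C4 (30 ⇐ 26 + 28).** Ring A is cut into the dihydrofuranyl(methoxy)carbene chromium complex 26 and the terminal alkyne 28. Buying ring A instead would require a 1,2,3,5-tetrasubstituted arene with a halogen on C7a and a ring B closure by C–O coupling at the hindered C2 alkoxide. The cut reduces 30 to a monocyclic enol ether that already holds C2, C3 and C1', plus a five-carbon alkyne. The forward reaction must insert the alkyne with its CH carbon next to the carbene carbon and must leave the three stereocentres alone.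

**C7a–C7 and the enol ether (26 ⇐ 23 ⇐ 21 ⇐ 20).** The carbene carbon is attached by lithiation of dihydrofuran 23 at C7a, addition to Cr(CO)6 and O-methylation. The enol ether comes from lactone 20 by reduction to lactol 21 and dehydration. A cycloisomerisation of a homopropargylic alcohol would be shorter on paper, but the anti alcohol it needs is not available with the same stereocontrol. The dehydration must be mild enough to preserve C2 and C3.

**C2–C3 and O1–C7a (20 ⇐ 19 ⇐ 17 ⇐ 16 ⇐ 13 + 10).** The lactone is cut at C2–C3 (aldol) and at the ester C–O bond (lactonisation) into succinate imide 13 and aldehyde 10. O1 thus arrives as the aldehyde oxygen and no substitution at C2 is needed. The succinate supplies C9 (imide carbonyl), C3, C3a and C7a in the right oxidation states, and a syn aldol translates into the trans ring. Because C1' cannot bias the aldehyde faces, an oxazolidinone auxiliary sets C2 and C3. The forward sequence needs a syn aldol on an α-quaternary aldehyde and a reduction of the C9 carboxyl that spares the lactone and the alkene.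

**C1'–C2' and C5'–C6' (10 ⇐ 9 ⇐ 8 ⇐ 7 ⇐ 5 + 6; 5 ⇐ 3 ⇐ 1 + 2).** Ring C is cut by a Diels–Alder disconnection into buta-1,3-diene 6 and the methylidene dioxolanone 5, which comes from (R)-lactic acid 1 and pivalaldehyde 2 through acetal 3. This sets C1' in one step from the chiral pool, independently of the rest. The forward reaction must add the diene anti to the tert-butyl group.

**Side branches (13 ⇐ 11 + 12; 28 ⇐ 27).** The imide is made by N-acylation of oxazolidinone 11 with acid chloride 12, and the alkyne by silylation of pent-4-yn-1-ol 27.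

## Roads not taken

**Alternative 1:** The cut is the C1'–C2' bond of ring C, made by an Ireland–Claisen ring contraction. The (6S)-6-ethenyl-3-silyloxy δ-lactone A1 would be converted with an amide base and a chlorosilane into its cyclic silyl ketene acetal, which rearranges through the boat transition state that the ring enforces. The lactone C–O bond at the allylic carbon breaks and the acid A2 appears with C1' set by chirality transfer from the carbinol carbon of A1.
- Merits: the quaternary centre derives from an easily made secondary carbinol, A2 arrives already O-silylated, and neither a pressurised diene nor a radical bromination is needed.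
- Weak points: A1 is itself a five- to six-step compound with its own asymmetric step, the acid must still be taken to the aldehyde, and the rearrangement answers only the ring C question.
- Comparison: this road replaces steps 1–5 only. It is the gentler chemistry, but the chosen route reaches the equivalent building block 9 from lactic acid in five operations of well-tried types, so the shorter count was kept.

**Alternative 2:** The cuts are C2–C3 and O1–C2 on a purchased ring A. Base would eliminate sulfinate from phenol A3 to give the ortho-quinone methide A4; the ylide from sulfonium salt A5 adds to the methide carbon (C3) and the phenoxide closes onto C2 with loss of the sulfide, a (4+1) annulation giving the trans amide A6.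
- Merits: ring A comes with all substituents in place, there is no chromium and no surplus oxygen on C4, and trans selectivity is inherent. The amide is also a handle on which ring C could be grown by two organometallic additions and ring-closing metathesis, with C1' controlled by chelation to O1. That would let C2 control C1', which the chosen plan cannot do.
- Weak points: A4 carries an alkyl group with hydrogens next to the methide carbon and can tautomerise to a 2-alkenylphenol before the ylide adds. The achiral A5 gives no absolute control, so a chiral sulfide or catalyst would have to be found. The chelation-controlled addition would have to distinguish two similar alkenyl chains.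
- Comparison: in step count to the dihydrobenzofuran core, and in avoiding stoichiometric chromium and the triflate reduction, this road is better. The chosen plan sets against it absolute control at C2 and C3 from a reliable auxiliary aldol and a C1' centre made beforehand with a known sense, at the price of a longer sequence.

**Alternative 3:** The cuts are C1'–C2' and C5'–C6'. Diene A8 would add thermally to the exocyclic alkene of dioxolanone A7 on the face anti to the tert-butyl group to give spiro adduct A9 with C1' fixed.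
- Merits: short, cheap, chiral-pool based, no metal.
- Weak points: as the strategy-defining step it settles one stereocentre only. The natural continuation with a purchased arene needs a halogen on C7a between the methoxyl and an acetic acid side chain, which is not a commercial pattern, and a ring B closure by aryl C–O coupling from an alkoxide next to the quaternary carbon.
- Comparison: the chosen plan contains this step (steps 1–3; A7 is 5 and A9 is 7), so its strengths are kept and the difference lies in how ring A arrives. A buy-the-arene continuation would avoid chromium and the C4 deoxygenation, which is a real advantage. The chosen plan sets against it that the benzannulation places all four ring A substituents in one operation from two simple partners and needs no bond formation at C2 by substitution.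

Key step: step 16

Assumption: the target configuration is read from the structure as 2S,3R,1'S,3'S,4'S (3'-OH cis to 1'-OH, 4'-OMe trans to both); compounds 1, 2, 6, 11, 12 and 27 are purchased.

## Route

Step 1
Reactants: 1 (R)-lactic acid; 2 pivalaldehyde
Product: 3 (2R,5R)-2-tert-butyl-5-methyl-1,3-dioxolan-4-one
Conditions: TsOH (cat.), H2SO4 (cat.), pentane, reflux, Dean–Stark; crystallisation at −78 °C
Reagents that add atoms: none
Why: Acid-catalysed acetalisation under water removal; the cis acetal predominates and crystallises, and the untouched lactic stereocentre thereby fixes the acetal carbon as R (self-regeneration of stereocentres).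

Step 2
Reactants: 3 (2R,5R)-2-tert-butyl-5-methyl-1,3-dioxolan-4-one
Product: 5 (2R)-2-tert-butyl-5-methylidene-1,3-dioxolan-4-one, via 5-bromo dioxolanone 4 (not isolated)
Conditions: NBS, AIBN (cat.), CCl4 (or PhCF3), reflux; then Et3N, Et2O, 0 °C to rt
Reagents that add atoms: none
Why: Wohl–Ziegler radical bromination at the captodative C5–H followed by E2 loss of HBr gives the exocyclic alkene; the acetal carbon is not involved and is now the only stereocentre.

Step 3
Reactants: 5 (2R)-2-tert-butyl-5-methylidene-1,3-dioxolan-4-one; 6 buta-1,3-diene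
Product: 7 (2R,5S)-2-tert-butyl-1,3-dioxaspiro[4.5]dec-7-en-4-one
Conditions: 6 (5 equiv), BHT (cat.), toluene, sealed vessel, 110 °C
Reagents that add atoms: none
Why: Thermal Diels–Alder reaction of an α-oxygenated acrylate-type alkene; the diene adds to the face of 5 opposite the tert-butyl group, so the new C1'–C2' bond lies anti to it and the spiro carbon (C1') is set as S; a symmetric diene raises no regio- or endo/exo question.

Step 4
Reactants: 7 (2R,5S)-2-tert-butyl-1,3-dioxaspiro[4.5]dec-7-en-4-one
Product: 8 methyl (1S)-1-hydroxycyclohex-3-ene-1-carboxylate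
Conditions: NaOMe (0.2 equiv), MeOH, 0 °C to rt
Reagents that add atoms: methanol, CO
Why: Methoxide opens the acylal carbonyl (transesterification) and the hemiacetal alkoxide expels pivalaldehyde; C1' is not a reacting centre and keeps its configuration.

Step 5
Reactants: 8 methyl (1S)-1-hydroxycyclohex-3-ene-1-carboxylate
Product: 9 methyl (1S)-1-(triethylsilyloxy)cyclohex-3-ene-1-carboxylate
Conditions: Et3SiOTf, 2,6-lutidine, CH2Cl2, 0 °C
Reagents that add atoms: triethylsilyl trifluoromethanesulfonate, CC[Si](CC)(CC)OS(=O)(=O)C(F)(F)F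
Why: Silyl triflate/lutidine silylation is the standard way to cap a hindered tertiary alcohol; the triethylsilyl ether should survive boron triflate, hydride, organolithium and palladium steps yet fall to fluoride together with the primary silyl ethers.

Step 6
Reactants: 9 methyl (1S)-1-(triethylsilyloxy)cyclohex-3-ene-1-carboxylate
Product: 10 (1S)-1-(triethylsilyloxy)cyclohex-3-ene-1-carbaldehyde
Conditions: i-Bu2AlH (1.1 equiv), CH2Cl2, −78 °C; aqueous KNaC4H4O6
Reagents that add atoms: none
Why: Partial reduction of an α-silyloxy ester; the tetrahedral aluminium alkoxide is stable at −78 °C and releases the aldehyde only on work-up, and the quaternary α-carbon excludes epimerisation.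

Step 7
Reactants: 11 (4S)-4-benzyl-1,3-oxazolidin-2-one; 12 methyl 4-chloro-4-oxobutanoate
Product: 13 methyl 4-[(4S)-4-benzyl-2-oxo-1,3-oxazolidin-3-yl]-4-oxobutanoate
Conditions: Et3N, DMAP (cat.), CH2Cl2, 0 °C to rt
Reagents that add atoms: none
Why: N-Acylation of the oxazolidinone by the acid chloride under nucleophilic catalysis; the ester end of 12 does not react under these conditions.

Step 8
Reactants: 13 methyl 4-[(4S)-4-benzyl-2-oxo-1,3-oxazolidin-3-yl]-4-oxobutanoate; 10 (1S)-1-(triethylsilyloxy)cyclohex-3-ene-1-carbaldehyde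
Product: 16 (4S)-4-benzyl-3-{(2S,3S)-5-oxo-2-[(1S)-1-(triethylsilyloxy)cyclohex-3-en-1-yl]oxolane-3-carbonyl}-1,3-oxazolidin-2-one, via dibutylboron Z-enolate 14 (not isolated), via open-chain aldol hydroxy ester 15 (not isolated)
Conditions: Bu2BOTf, i-Pr2NEt, CH2Cl2, 0 °C; 10, −78 to 0 °C; pH 7 buffer, MeOH, H2O2, 0 °C; crude with PPTS (cat.), toluene, 50 °C
Reagents that add atoms: none
Why: Evans syn aldol reaction: the Z-boron enolate of the imide reacts through a Zimmerman–Traxler chair on the enolate face away from the benzyl group, which sets C2 (S) and C3 under auxiliary control, and the aldehyde α-centre, whose two ring arms are sterically alike, causes no mismatch. The γ-hydroxy ester then lactonises, and the syn aldol relationship becomes the trans lactone in which O1 is already tied to the future C7a.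

Step 9
Reactants: 16 (4S)-4-benzyl-3-{(2S,3S)-5-oxo-2-[(1S)-1-(triethylsilyloxy)cyclohex-3-en-1-yl]oxolane-3-carbonyl}-1,3-oxazolidin-2-one
Product: 17 (2S,3S)-5-oxo-2-[(1S)-1-(triethylsilyloxy)cyclohex-3-en-1-yl]oxolane-3-carboxylic acid
Conditions: LiOH, H2O2, THF/H2O, 0 °C; Na2SO3; 1 M HCl to pH 3, 0 °C
Reagents that add atoms: hydrogen peroxide (as LiOOH), OO
Why: Hydroperoxide attacks the exocyclic imide carbonyl selectively and frees the auxiliary; any lactone opening is reversed on acidification, and the trans arrangement at C3 is the stable one, so epimerisation has no driving force.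

Step 10
Reactants: 17 (2S,3S)-5-oxo-2-[(1S)-1-(triethylsilyloxy)cyclohex-3-en-1-yl]oxolane-3-carboxylic acid
Product: 19 (4R,5S)-4-(hydroxymethyl)-5-[(1S)-1-(triethylsilyloxy)cyclohex-3-en-1-yl]oxolan-2-one, via isobutyl carbonic mixed anhydride 18 (not isolated)
Conditions: i-BuOCOCl, N-methylmorpholine, THF, −15 °C; then NaBH4, H2O, −15 to 0 °C
Reagents that add atoms: none
Why: Mixed carbonic anhydride reduction: NaBH4 reduces the activated acyl group within minutes at low temperature while the γ-lactone survives, and the ring alkene, which a borane reduction of the acid would hydroborate, is not touched.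

Step 11
Reactants: 19 (4R,5S)-4-(hydroxymethyl)-5-[(1S)-1-(triethylsilyloxy)cyclohex-3-en-1-yl]oxolan-2-one
Product: 20 (4R,5S)-4-{[tert-butyl(dimethyl)silyl]oxymethyl}-5-[(1S)-1-(triethylsilyloxy)cyclohex-3-en-1-yl]oxolan-2-one
Conditions: t-BuMe2SiCl, imidazole, DMF, 0 °C to rt
Reagents that add atoms: tert-butyldimethylsilyl chloride, CC(C)(C)[Si](C)(C)Cl
Why: Standard silylation of a primary alcohol; the mild base avoids translactonisation between the C9 hydroxyl and the lactone carbonyl.

Step 12
Reactants: 20 (4R,5S)-4-{[tert-butyl(dimethyl)silyl]oxymethyl}-5-[(1S)-1-(triethylsilyloxy)cyclohex-3-en-1-yl]oxolan-2-one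
Product: 21 (4R,5S)-4-{[tert-butyl(dimethyl)silyl]oxymethyl}-5-[(1S)-1-(triethylsilyloxy)cyclohex-3-en-1-yl]oxolan-2-ol (both anomers)
Conditions: i-Bu2AlH (1.1 equiv), CH2Cl2, −78 °C; aqueous KNaC4H4O6
Reagents that add atoms: none
Why: Partial reduction of a γ-lactone to the lactol with one hydride equivalent at −78 °C; silyl ethers and the alkene are inert.

Step 13
Reactants: 21 (4R,5S)-4-{[tert-butyl(dimethyl)silyl]oxymethyl}-5-[(1S)-1-(triethylsilyloxy)cyclohex-3-en-1-yl]oxolan-2-ol
Product: 23 (2S,3R)-3-{[tert-butyl(dimethyl)silyl]oxymethyl}-2-[(1S)-1-(triethylsilyloxy)cyclohex-3-en-1-yl]-2,3-dihydrofuran, via anomeric mesylate 22 (not isolated)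
Conditions: MsCl, Et3N (5 equiv), CH2Cl2, −30 °C to reflux; chromatography on Et3N-washed silica
Reagents that add atoms: none
Why: Mesylation of the lactol hydroxyl and base-assisted loss of methanesulfonate through the oxocarbenium ion, with removal of a proton from C3a, gives the cyclic enol ether as in furanoid glycal preparations; C2 and C3 are not reacting centres.

Step 14
Reactants: 23 (2S,3R)-3-{[tert-butyl(dimethyl)silyl]oxymethyl}-2-[(1S)-1-(triethylsilyloxy)cyclohex-3-en-1-yl]-2,3-dihydrofuran
Product: 26 pentacarbonyl{[(4R,5S)-4-{[tert-butyl(dimethyl)silyl]oxymethyl}-5-[(1S)-1-(triethylsilyloxy)cyclohex-3-en-1-yl]-4,5-dihydrofuran-2-yl](methoxy)methylidene}chromium, via 2-lithio-dihydrofuran 24 (not isolated), via lithium acylchromate 25 (not isolated)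
Conditions: t-BuLi (1.3 equiv), THF, −78 to 0 °C; Cr(CO)6, Et2O, 0 °C to rt; Me3OBF4, CH2Cl2, 0 °C
Reagents that add atoms: hexacarbonylchromium Cr(CO)6, O=C=[Cr](=C=O)(=C=O)(=C=O)(=C=O)=C=O; trimethyloxonium tetrafluoroborate Me3OBF4, C[O+](C)C.F[B-](F)(F)F
Why: Fischer carbene synthesis: the vinylic hydrogen on the oxygen-bearing enol ether carbon (C7a) is the kinetically most acidic, the vinyllithium adds to a carbonyl ligand of Cr(CO)6 to give the acylchromate, and the hard oxonium salt methylates it on oxygen; lithiated glycals and dihydropyrans are converted into such complexes in the same way.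

Step 15
Reactants: 27 pent-4-yn-1-ol
Product: 28 tert-butyl(dimethyl)(pent-4-yn-1-yloxy)silane
Conditions: t-BuMe2SiCl, imidazole, CH2Cl2, rt
Reagents that add atoms: tert-butyldimethylsilyl chloride, CC(C)(C)[Si](C)(C)Cl
Why: Standard silylation; the ether keeps the chain hydroxyl from trapping the ketene intermediate of the benzannulation and from being triflated later.

Step 16
Reactants: 26 pentacarbonyl{[(4R,5S)-4-{[tert-butyl(dimethyl)silyl]oxymethyl}-5-[(1S)-1-(triethylsilyloxy)cyclohex-3-en-1-yl]-4,5-dihydrofuran-2-yl](methoxy)methylidene}chromium; 28 tert-butyl(dimethyl)(pent-4-yn-1-yloxy)silane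
Product: 30 (2S,3R)-3-{[tert-butyl(dimethyl)silyl]oxymethyl}-5-{3-[tert-butyl(dimethyl)silyl]oxypropyl}-7-methoxy-2-[(1S)-1-(triethylsilyloxy)cyclohex-3-en-1-yl]-2,3-dihydro-1-benzofuran-4-ol, via tricarbonylchromium arene complex 29 (not isolated)
Conditions: 28 (2 equiv), THF (0.05 M), 50 °C, argon; then air, Et2O, rt
Reagents that add atoms: none
Why: Dötz benzannulation. Thermal loss of one carbonyl ligand from 26 opens a site for alkyne 28, which inserts into the Cr=C bond with its unsubstituted carbon bonded to the carbene carbon (C6–C7); carbonyl insertion then gives a chromium-bound dienylketene (C4–C5), whose ketene carbon closes onto C3a by a 6π-electrocyclisation (ring A), and tautomerisation of the cyclohexadienone gives the phenol as its Cr(CO)3 complex 29, which air decomplexes. The closest known reaction type is the benzannulation of dihydropyranyl- and glycal-derived methoxycarbene chromium complexes with terminal alkynes. No stereocentre is formed, and C2, C3 and C1' are spectators under neutral conditions at 50 °C. The step needs regioselectivity (chain on C5, not C6), which the difference between hydrogen and alkyl on a terminal alkyne secures. It also needs the phenol to win over cyclobutenone or furan products, which an alkenyl carbene with a hydrogen on C3a in a donor solvent favours. The silyl ethers on both partners keep hydroxyl groups from intercepting the ketene.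

Step 17
Reactants: 30 (2S,3R)-3-{[tert-butyl(dimethyl)silyl]oxymethyl}-5-{3-[tert-butyl(dimethyl)silyl]oxypropyl}-7-methoxy-2-[(1S)-1-(triethylsilyloxy)cyclohex-3-en-1-yl]-2,3-dihydro-1-benzofuran-4-ol
Product: 31 (2S,3R)-3-{[tert-butyl(dimethyl)silyl]oxymethyl}-5-{3-[tert-butyl(dimethyl)silyl]oxypropyl}-7-methoxy-2-[(1S)-1-(triethylsilyloxy)cyclohex-3-en-1-yl]-2,3-dihydro-1-benzofuran-4-yl trifluoromethanesulfonate
Conditions: Tf2O, pyridine, CH2Cl2, 0 °C
Reagents that add atoms: trifluoromethanesulfonic anhydride, O=S(=O)(OS(=O)(=O)C(F)(F)F)C(F)(F)F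
Why: O-Sulfonylation of the phenol turns the surplus C4 oxygen into a leaving group for palladium; it is run on freshly prepared 30 because hydroquinone monoethers oxidise easily.

Step 18
Reactants: 31 (2S,3R)-3-{[tert-butyl(dimethyl)silyl]oxymethyl}-5-{3-[tert-butyl(dimethyl)silyl]oxypropyl}-7-methoxy-2-[(1S)-1-(triethylsilyloxy)cyclohex-3-en-1-yl]-2,3-dihydro-1-benzofuran-4-yl trifluoromethanesulfonate
Product: 32 (2S,3R)-3-{[tert-butyl(dimethyl)silyl]oxymethyl}-5-{3-[tert-butyl(dimethyl)silyl]oxypropyl}-7-methoxy-2-[(1S)-1-(triethylsilyloxy)cyclohex-3-en-1-yl]-2,3-dihydro-1-benzofuran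
Conditions: Pd(OAc)2 (5 mol%), dppf (10 mol%), HCO2H, Et3N, DMF, 70 °C
Reagents that add atoms: none
Why: Palladium-catalysed hydrogenolysis of an aryl triflate with formate as hydride source (oxidative addition to zerovalent palladium, formate exchange, decarboxylation, C–H reductive elimination); the buffered medium spares the silyl ethers and the isolated alkene is not reduced.

Step 19
Reactants: 32 (2S,3R)-3-{[tert-butyl(dimethyl)silyl]oxymethyl}-5-{3-[tert-butyl(dimethyl)silyl]oxypropyl}-7-methoxy-2-[(1S)-1-(triethylsilyloxy)cyclohex-3-en-1-yl]-2,3-dihydro-1-benzofuran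
Product: 33 (1S)-1-[(2S,3R)-3-(hydroxymethyl)-5-(3-hydroxypropyl)-7-methoxy-2,3-dihydro-1-benzofuran-2-yl]cyclohex-3-en-1-ol
Conditions: Bu4NF (5 equiv), THF, rt to 45 °C
Reagents that add atoms: none
Why: Fluoride cleaves all three Si–O bonds; gentle warming deals with the hindered tertiary triethylsilyl ether, so no selective deprotection is needed.

Step 20
Reactants: 33 (1S)-1-[(2S,3R)-3-(hydroxymethyl)-5-(3-hydroxypropyl)-7-methoxy-2,3-dihydro-1-benzofuran-2-yl]cyclohex-3-en-1-ol
Product: 34 (1S,3S,6R)-3-[(2S,3R)-3-(hydroxymethyl)-5-(3-hydroxypropyl)-7-methoxy-2,3-dihydro-1-benzofuran-2-yl]-7-oxabicyclo[4.1.0]heptan-3-ol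
Conditions: VO(acac)2 (5 mol%), t-BuOOH, CH2Cl2, 0 °C to rt
Reagents that add atoms: tert-butyl hydroperoxide, CC(C)(C)OO
Why: Vanadium-catalysed hydroxyl-directed epoxidation: the peroxo vanadate bound to the axial homoallylic C1' hydroxyl delivers oxygen to the alkene face cis to it, which sets C3' (S) and C4' (R); the primary hydroxyls are too remote to direct, and the large C2 substituent keeps the C1' hydroxyl axial.

Step 21
Reactants: 34 (1S,3S,6R)-3-[(2S,3R)-3-(hydroxymethyl)-5-(3-hydroxypropyl)-7-methoxy-2,3-dihydro-1-benzofuran-2-yl]-7-oxabicyclo[4.1.0]heptan-3-ol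
Product: 35 (1S,3S,4S)-1-[(2S,3R)-3-(hydroxymethyl)-5-(3-hydroxypropyl)-7-methoxy-2,3-dihydro-1-benzofuran-2-yl]-4-methoxycyclohexane-1,3-diol
Conditions: camphorsulfonic acid (10 mol%), MeOH, 0 °C to rt
Reagents that add atoms: methanol, CO
Why: Acid-catalysed trans-diaxial epoxide opening (Fürst–Plattner rule): in the half-chair with the C2 substituent equatorial and the C1' hydroxyl axial, methanol attacks C4' axially from the face opposite the epoxide oxygen, which inverts C4' to S and leaves the C3' oxygen (S) cis to the C1' hydroxyl. Attack at C3' would need the large group axial and is also disfavoured by the inductive effect of the C1' oxygen.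

## Compound list

1 | (R)-lactic acid, (2R)-2-hydroxypropanoic acid | C[C@@H](O)C(=O)O | starting material
2 | pivalaldehyde, 2,2-dimethylpropanal | CC(C)(C)C=O | starting material
3 | (2R,5R)-2-tert-butyl-5-methyl-1,3-dioxolan-4-one (cis) | O=C1[C@@H](C)O[C@@H](C(C)(C)C)O1 | intermediate
4 | (2S,5S)-5-bromo-2-tert-butyl-5-methyl-1,3-dioxolan-4-one (Br trans to tert-butyl) | O=C1[C@@](Br)(C)O[C@@H](C(C)(C)C)O1 | intermediate (not isolated)
5 | (2R)-2-tert-butyl-5-methylidene-1,3-dioxolan-4-one | O=C1C(=C)O[C@@H](C(C)(C)C)O1 | intermediate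
6 | buta-1,3-diene | C=CC=C | starting material
7 | (2R,5S)-2-tert-butyl-1,3-dioxaspiro[4.5]dec-7-en-4-one | O=C1[C@@]2(CCC=CC2)O[C@@H](C(C)(C)C)O1 | intermediate
8 | methyl (1S)-1-hydroxycyclohex-3-ene-1-carboxylate | COC(=O)[C@]1(O)CCC=CC1 | intermediate
9 | methyl (1S)-1-(triethylsilyloxy)cyclohex-3-ene-1-carboxylate | COC(=O)[C@]1(O[Si](CC)(CC)CC)CCC=CC1 | intermediate
10 | (1S)-1-(triethylsilyloxy)cyclohex-3-ene-1-carbaldehyde | O=C[C@]1(O[Si](CC)(CC)CC)CCC=CC1 | intermediate
11 | (4S)-4-benzyl-1,3-oxazolidin-2-one | O=C1N[C@@H](Cc2ccccc2)CO1 | starting material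
12 | methyl 4-chloro-4-oxobutanoate | COC(=O)CCC(Cl)=O | starting material
13 | methyl 4-[(4S)-4-benzyl-2-oxo-1,3-oxazolidin-3-yl]-4-oxobutanoate | COC(=O)CCC(=O)N1[C@@H](Cc2ccccc2)COC1=O | intermediate
14 | methyl (3Z)-4-[(4S)-4-benzyl-2-oxo-1,3-oxazolidin-3-yl]-4-(dibutylboranyloxy)but-3-enoate | CCCCB(CCCC)O/C(=C\CC(=O)OC)N1[C@@H](Cc2ccccc2)COC1=O | intermediate (not isolated)
15 | methyl (3S,4S)-3-{[(4S)-4-benzyl-2-oxo-1,3-oxazolidin-3-yl]carbonyl}-4-hydroxy-4-[(1S)-1-(triethylsilyloxy)cyclohex-3-en-1-yl]butanoate | O[C@H]([C@]1(O[Si](CC)(CC)CC)CCC=CC1)[C@H](CC(=O)OC)C(=O)N2[C@@H](Cc3ccccc3)COC2=O | intermediate (not isolated)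
16 | (4S)-4-benzyl-3-{(2S,3S)-5-oxo-2-[(1S)-1-(triethylsilyloxy)cyclohex-3-en-1-yl]oxolane-3-carbonyl}-1,3-oxazolidin-2-one (trans lactone) | O=C1O[C@H]([C@]2(O[Si](CC)(CC)CC)CCC=CC2)[C@H](C1)C(=O)N3[C@@H](Cc4ccccc4)COC3=O | intermediate
17 | (2S,3S)-5-oxo-2-[(1S)-1-(triethylsilyloxy)cyclohex-3-en-1-yl]oxolane-3-carboxylic acid | O=C1O[C@H]([C@]2(O[Si](CC)(CC)CC)CCC=CC2)[C@H](C1)C(=O)O | intermediate
18 | (2S,3S)-5-oxo-2-[(1S)-1-(triethylsilyloxy)cyclohex-3-en-1-yl]oxolane-3-carboxylic 2-methylpropyl carbonic anhydride | O=C1O[C@H]([C@]2(O[Si](CC)(CC)CC)CCC=CC2)[C@H](C1)C(=O)OC(=O)OCC(C)C | intermediate (not isolated)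
19 | (4R,5S)-4-(hydroxymethyl)-5-[(1S)-1-(triethylsilyloxy)cyclohex-3-en-1-yl]oxolan-2-one | O=C1O[C@H]([C@]2(O[Si](CC)(CC)CC)CCC=CC2)[C@H](C1)CO | intermediate
20 | (4R,5S)-4-{[tert-butyl(dimethyl)silyl]oxymethyl}-5-[(1S)-1-(triethylsilyloxy)cyclohex-3-en-1-yl]oxolan-2-one | O=C1O[C@H]([C@]2(O[Si](CC)(CC)CC)CCC=CC2)[C@H](C1)CO[Si](C)(C)C(C)(C)C | intermediate
21 | (4R,5S)-4-{[tert-butyl(dimethyl)silyl]oxymethyl}-5-[(1S)-1-(triethylsilyloxy)cyclohex-3-en-1-yl]oxolan-2-ol (both anomers) | OC1O[C@H]([C@]2(O[Si](CC)(CC)CC)CCC=CC2)[C@H](C1)CO[Si](C)(C)C(C)(C)C | intermediate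
22 | (4R,5S)-4-{[tert-butyl(dimethyl)silyl]oxymethyl}-5-[(1S)-1-(triethylsilyloxy)cyclohex-3-en-1-yl]oxolan-2-yl methanesulfonate | CS(=O)(=O)OC1O[C@H]([C@]2(O[Si](CC)(CC)CC)CCC=CC2)[C@H](C1)CO[Si](C)(C)C(C)(C)C | intermediate (not isolated)
23 | (2S,3R)-3-{[tert-butyl(dimethyl)silyl]oxymethyl}-2-[(1S)-1-(triethylsilyloxy)cyclohex-3-en-1-yl]-2,3-dihydrofuran | C1=C[C@H](CO[Si](C)(C)C(C)(C)C)[C@@H]([C@]2(O[Si](CC)(CC)CC)CCC=CC2)O1 | intermediate
24 | [(4R,5S)-4-{[tert-butyl(dimethyl)silyl]oxymethyl}-5-[(1S)-1-(triethylsilyloxy)cyclohex-3-en-1-yl]-4,5-dihydrofuran-2-yl]lithium | [Li]C1=C[C@H](CO[Si](C)(C)C(C)(C)C)[C@@H]([C@]2(O[Si](CC)(CC)CC)CCC=CC2)O1 | intermediate (not isolated)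
25 | lithium pentacarbonyl{[(4R,5S)-4-{[tert-butyl(dimethyl)silyl]oxymethyl}-5-[(1S)-1-(triethylsilyloxy)cyclohex-3-en-1-yl]-4,5-dihydrofuran-2-yl]carbonyl}chromate | [Li+].[O-]C(=[Cr](=C=O)(=C=O)(=C=O)(=C=O)=C=O)C1=C[C@H](CO[Si](C)(C)C(C)(C)C)[C@@H]([C@]2(O[Si](CC)(CC)CC)CCC=CC2)O1 | intermediate (not isolated)
26 | pentacarbonyl{[(4R,5S)-4-{[tert-butyl(dimethyl)silyl]oxymethyl}-5-[(1S)-1-(triethylsilyloxy)cyclohex-3-en-1-yl]-4,5-dihydrofuran-2-yl](methoxy)methylidene}chromium | COC(=[Cr](=C=O)(=C=O)(=C=O)(=C=O)=C=O)C1=C[C@H](CO[Si](C)(C)C(C)(C)C)[C@@H]([C@]2(O[Si](CC)(CC)CC)CCC=CC2)O1 | intermediate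
27 | pent-4-yn-1-ol | C#CCCCO | starting material
28 | tert-butyl(dimethyl)(pent-4-yn-1-yloxy)silane | C#CCCCO[Si](C)(C)C(C)(C)C | intermediate
29 | tricarbonyl(η6-arene)chromium complex of 30 (arene and Cr(CO)3 written as two parts) | COc1cc(CCCO[Si](C)(C)C(C)(C)C)c(O)c2c1O[C@H]([C@]1(O[Si](CC)(CC)CC)CCC=CC1)[C@H]2CO[Si](C)(C)C(C)(C)C.O=C=[Cr](=C=O)=C=O | intermediate (not isolated)
30 | (2S,3R)-3-{[tert-butyl(dimethyl)silyl]oxymethyl}-5-{3-[tert-butyl(dimethyl)silyl]oxypropyl}-7-methoxy-2-[(1S)-1-(triethylsilyloxy)cyclohex-3-en-1-yl]-2,3-dihydro-1-benzofuran-4-ol | COc1cc(CCCO[Si](C)(C)C(C)(C)C)c(O)c2c1O[C@H]([C@]1(O[Si](CC)(CC)CC)CCC=CC1)[C@H]2CO[Si](C)(C)C(C)(C)C | intermediate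
31 | 4-trifluoromethanesulfonate of 30 | COc1cc(CCCO[Si](C)(C)C(C)(C)C)c(OS(=O)(=O)C(F)(F)F)c2c1O[C@H]([C@]1(O[Si](CC)(CC)CC)CCC=CC1)[C@H]2CO[Si](C)(C)C(C)(C)C | intermediate
32 | (2S,3R)-3-{[tert-butyl(dimethyl)silyl]oxymethyl}-5-{3-[tert-butyl(dimethyl)silyl]oxypropyl}-7-methoxy-2-[(1S)-1-(triethylsilyloxy)cyclohex-3-en-1-yl]-2,3-dihydro-1-benzofuran | COc1cc(CCCO[Si](C)(C)C(C)(C)C)cc2c1O[C@H]([C@]1(O[Si](CC)(CC)CC)CCC=CC1)[C@H]2CO[Si](C)(C)C(C)(C)C | intermediate
33 | (1S)-1-[(2S,3R)-3-(hydroxymethyl)-5-(3-hydroxypropyl)-7-methoxy-2,3-dihydro-1-benzofuran-2-yl]cyclohex-3-en-1-ol | COc1cc(CCCO)cc2c1O[C@H]([C@]1(O)CCC=CC1)[C@H]2CO | intermediate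
34 | (1S,3S,6R)-3-[(2S,3R)-3-(hydroxymethyl)-5-(3-hydroxypropyl)-7-methoxy-2,3-dihydro-1-benzofuran-2-yl]-7-oxabicyclo[4.1.0]heptan-3-ol (epoxide cis to the hydroxyl) | COc1cc(CCCO)cc2c1O[C@H]([C@]1(O)CC[C@H]3O[C@H]3C1)[C@H]2CO | intermediate
35 | (1S,3S,4S)-1-[(2S,3R)-3-(hydroxymethyl)-5-(3-hydroxypropyl)-7-methoxy-2,3-dihydro-1-benzofuran-2-yl]-4-methoxycyclohexane-1,3-diol | COc1cc(CCCO)cc2c1O[C@H]([C@]1(O)CC[C@H](OC)[C@@H](O)C1)[C@H]2CO | target

## Step count and risk

Total: 21 steps. Longest linear sequence: 19 steps (steps 1–6, 8–14, 16–21); steps 7 and 15 are side branches.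

**Step 16 (key step).** The oxygen-rich alkenylcarbene may decompose before the alkyne is taken up, the vinylcarbene or vinylketene intermediate may be diverted (incomplete carbonyl insertion, cyclobutenone or furan formation), and the electron-rich phenol may be oxidised during decomplexation. The cause is the high electron density and the steric load next to the metal.

Fallback, setting out from 20 and returning at 32, builds ring A on the lactone without chromium:
- The lithium enolate of 20 (LiN(SiMe3)2, THF, −78 °C) is alkylated with 2,3-dibromopropene to the 2-bromoallyl lactone F1.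
- B-alkyl Suzuki–Miyaura coupling with the 9-BBN adduct of tert-butyl(dimethyl)(prop-2-enyloxy)silane (Pd(dppf)Cl2, K3PO4) gives the 2-methylidene-5-silyloxypentyl lactone F2.
- KN(SiMe3)2 and (PhO)2P(O)Cl convert it into the ketene acetal phosphate F3.
- Carbonylative Stille coupling with tributyl(ethenyl)stannane under CO (Pd(PPh3)4, LiCl) gives the dihydrofuranyl vinyl ketone F4.
- Ring-closing metathesis with the second-generation Grubbs catalyst closes C5=C6, and the cyclohexadienone tautomerises to the C7 phenol F5.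
- O-Methylation (MeI, K2CO3) gives 32, bypassing steps 12–18.

**Step 8.** Addition of the boron enolate to the α-quaternary, α-silyloxy aldehyde may be slow or incomplete, and retro-aldol cleavage may compete while the hindered hydroxyl lactonises.

Fallback, setting out from 10 and returning at 19, sets C2 by catalyst-controlled alkynylation and C3 by conjugate addition:
- Methyl propiolate is added to 10 with Me2Zn and the ProPhenol ligand enantiomer that delivers the 4S carbinol, giving the propargylic alcohol F6.
- Semihydrogenation over Pd/CaCO3 poisoned with Pb(OAc)2, with lactonisation in the same pot, gives the butenolide F7.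
- Benzophenone-sensitised photoaddition of methanol places the hydroxymethyl group on C3 trans to the C2 substituent and gives 19.

**Step 13.** Elimination may stop at an anomeric chloride or a bis-lactol ether, and the enol ether may be hydrated or decompose on isolation, because the oxocarbenium ion is flanked by a bulky centre and the product is acid-labile.

Fallback, setting out from 20 and returning at 23, avoids the lactol: KN(SiMe3)2 and (PhO)2P(O)Cl convert 20 into the ketene acetal phosphate F8, and palladium-catalysed reductive cleavage of its C–O(P) bond (Pd(PPh3)4, LiCl, Bu3SnH) gives 23.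

**Step 14.** Lithiation may be incomplete or misdirected (removal of the allylic C3 hydrogen followed by ring opening), O-methylation of the acylchromate may be inefficient, and material may be lost on chromatography.

Fallback, setting out from 20 and returning at 24, generates the anion by tin–lithium exchange instead of deprotonation: the ketene acetal phosphate F8 is stannylated (Pd(PPh3)4, Me3SnSnMe3, LiCl) to the vinylstannane F9, and MeLi in THF at −78 °C then gives 24, which is taken on with Cr(CO)6 as in step 14.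

## Further compounds

F1 | step 16 | (4R,5S)-3-(2-bromoprop-2-en-1-yl)-4-{[tert-butyl(dimethyl)silyl]oxymethyl}-5-[(1S)-1-(triethylsilyloxy)cyclohex-3-en-1-yl]oxolan-2-one (C3 not defined) | O=C1O[C@H]([C@]2(O[Si](CC)(CC)CC)CCC=CC2)[C@H](C1CC(Br)=C)CO[Si](C)(C)C(C)(C)C
F2 | step 16 | (4R,5S)-4-{[tert-butyl(dimethyl)silyl]oxymethyl}-3-{5-[tert-butyl(dimethyl)silyl]oxy-2-methylidenepentyl}-5-[(1S)-1-(triethylsilyloxy)cyclohex-3-en-1-yl]oxolan-2-one (C3 not defined) | O=C1O[C@H]([C@]2(O[Si](CC)(CC)CC)CCC=CC2)[C@H](C1CC(=C)CCCO[Si](C)(C)C(C)(C)C)CO[Si](C)(C)C(C)(C)C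
F3 | step 16 | (4R,5S)-4-{[tert-butyl(dimethyl)silyl]oxymethyl}-3-{5-[tert-butyl(dimethyl)silyl]oxy-2-methylidenepentyl}-5-[(1S)-1-(triethylsilyloxy)cyclohex-3-en-1-yl]-4,5-dihydrofuran-2-yl diphenyl phosphate | C=C(CCCO[Si](C)(C)C(C)(C)C)CC1=C(OP(=O)(Oc2ccccc2)Oc2ccccc2)O[C@H]([C@]2(O[Si](CC)(CC)CC)CCC=CC2)[C@H]1CO[Si](C)(C)C(C)(C)C
F4 | step 16 | 1-[(4R,5S)-4-{[tert-butyl(dimethyl)silyl]oxymethyl}-3-{5-[tert-butyl(dimethyl)silyl]oxy-2-methylidenepentyl}-5-[(1S)-1-(triethylsilyloxy)cyclohex-3-en-1-yl]-4,5-dihydrofuran-2-yl]prop-2-en-1-one | C=C(CCCO[Si](C)(C)C(C)(C)C)CC1=C(C(=O)C=C)O[C@H]([C@]2(O[Si](CC)(CC)CC)CCC=CC2)[C@H]1CO[Si](C)(C)C(C)(C)C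
F5 | step 16 | (2S,3R)-3-{[tert-butyl(dimethyl)silyl]oxymethyl}-5-{3-[tert-butyl(dimethyl)silyl]oxypropyl}-2-[(1S)-1-(triethylsilyloxy)cyclohex-3-en-1-yl]-2,3-dihydro-1-benzofuran-7-ol | Oc1cc(CCCO[Si](C)(C)C(C)(C)C)cc2c1O[C@H]([C@]1(O[Si](CC)(CC)CC)CCC=CC1)[C@H]2CO[Si](C)(C)C(C)(C)C
F6 | step 8 | methyl (4S)-4-hydroxy-4-[(1S)-1-(triethylsilyloxy)cyclohex-3-en-1-yl]but-2-ynoate | COC(=O)C#C[C@H](O)[C@]1(O[Si](CC)(CC)CC)CCC=CC1
F7 | step 8 | (5S)-5-[(1S)-1-(triethylsilyloxy)cyclohex-3-en-1-yl]furan-2(5H)-one | O=C1C=C[C@@H]([C@]2(O[Si](CC)(CC)CC)CCC=CC2)O1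
F8 | step 13 | (4R,5S)-4-{[tert-butyl(dimethyl)silyl]oxymethyl}-5-[(1S)-1-(triethylsilyloxy)cyclohex-3-en-1-yl]-4,5-dihydrofuran-2-yl diphenyl phosphate | O=P(Oc1ccccc1)(Oc1ccccc1)OC1=C[C@H](CO[Si](C)(C)C(C)(C)C)[C@@H]([C@]2(O[Si](CC)(CC)CC)CCC=CC2)O1
F9 | step 14 | trimethyl[(4R,5S)-4-{[tert-butyl(dimethyl)silyl]oxymethyl}-5-[(1S)-1-(triethylsilyloxy)cyclohex-3-en-1-yl]-4,5-dihydrofuran-2-yl]stannane | C[Sn](C)(C)C1=C[C@H](CO[Si](C)(C)C(C)(C)C)[C@@H]([C@]2(O[Si](CC)(CC)CC)CCC=CC2)O1
A1 | alternative 1 | (6S)-3-[tert-butyl(dimethyl)silyl]oxy-6-ethenyloxan-2-one (C3 not defined) | C=C[C@@H]1CCC(O[Si](C)(C)C(C)(C)C)C(=O)O1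
A2 | alternative 1 | (1S)-1-[tert-butyl(dimethyl)silyl]oxycyclohex-3-ene-1-carboxylic acid | OC(=O)[C@]1(O[Si](C)(C)C(C)(C)C)CCC=CC1
A3 | alternative 2 | 2-{2-[tert-butyl(dimethyl)silyl]oxy-1-[(4-methylphenyl)sulfonyl]ethyl}-4-{3-[tert-butyl(dimethyl)silyl]oxypropyl}-6-methoxyphenol | COc1cc(CCCO[Si](C)(C)C(C)(C)C)cc(C(CO[Si](C)(C)C(C)(C)C)S(=O)(=O)c2ccc(C)cc2)c1O
A4 | alternative 2 | 6-{2-[tert-butyl(dimethyl)silyl]oxyethylidene}-4-{3-[tert-butyl(dimethyl)silyl]oxypropyl}-2-methoxycyclohexa-2,4-dien-1-one | COC1=CC(CCCO[Si](C)(C)C(C)(C)C)=CC(=CCO[Si](C)(C)C(C)(C)C)C1=O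
A5 | alternative 2 | {2-[methoxy(methyl)amino]-2-oxoethyl}dimethylsulfonium bromide | C[S+](C)CC(=O)N(C)OC.[Br-]
A6 | alternative 2 | (2S,3R)-3-{[tert-butyl(dimethyl)silyl]oxymethyl}-5-{3-[tert-butyl(dimethyl)silyl]oxypropyl}-N,7-dimethoxy-N-methyl-2,3-dihydro-1-benzofuran-2-carboxamide | COc1cc(CCCO[Si](C)(C)C(C)(C)C)cc2c1O[C@H](C(=O)N(C)OC)[C@H]2CO[Si](C)(C)C(C)(C)C
A7 | alternative 3 | (2R)-2-tert-butyl-5-methylidene-1,3-dioxolan-4-one (identical with 5) | O=C1C(=C)O[C@@H](C(C)(C)C)O1
A8 | alternative 3 | buta-1,3-diene (identical with 6) | C=CC=C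
A9 | alternative 3 | (2R,5S)-2-tert-butyl-1,3-dioxaspiro[4.5]dec-7-en-4-one (identical with 7) | O=C1[C@@]2(CCC=CC2)O[C@@H](C(C)(C)C)O1
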